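**Retrosynthetic overview**
1. Target ⇐ two neutral hydrogenolyses: removal of an aryl O-benzyl group, and N–O cleavage/hydrolysis of a 3-aryl-2-isoxazoline that masks the ArCOCH2CH2OH chain.
2. C9 alcohol ⇐ ester. C7 and C8 are both set in one step by Ru-catalysed asymmetric transfer hydrogenation with dynamic kinetic resolution (ATH-DKR) of a racemic α-aryloxy-β-keto ester (key step).
3. C8–O(aryl) bond ⇐ hindered phenol + α-bromo-β-keto ester, with no stereocontrol needed at that stage.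
4. Phenol fragment ⇐ 5-hydroxyvanillin by 3-O-benzylation of its dianion, oxime formation and nitrile oxide/ethylene [3+2] cycloaddition.
5. Ring order: both benzene rings are bought. The only ring made is the temporary 4,5-dihydroisoxazole (step 3), which is opened again in step 8.

Assumption: the SMILES is read as the threo-(7S,8S) isomer, i.e. (1S,2S) in propane-1,3-diol numbering; salt, enolate and catalyst-bound forms of a compound are not numbered separately.

**Route**

Step 1
Reactants: 1 5-hydroxyvanillin (3,4-dihydroxy-5-methoxybenzaldehyde)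
Product: 2 3-(benzyloxy)-4-hydroxy-5-methoxybenzaldehyde
Conditions: NaH (2.2 equiv), DMSO, rt; BnBr (1.0 equiv), rt; aq HCl work-up
Reagents that add atoms: benzyl bromide, BrCc1ccccc1
Why: Regioselective Williamson etherification of the dianion: the 4-phenoxide is delocalised into the para CHO and flanked by two ortho groups, so the more basic 3-phenoxide takes the single equivalent of BnBr.

Step 2
Reactants: 2 3-(benzyloxy)-4-hydroxy-5-methoxybenzaldehyde
Product: 3 (E)-3-(benzyloxy)-4-hydroxy-5-methoxybenzaldehyde oxime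
Conditions: NH2OH·HCl (1.3 equiv), NaOAc (1.5 equiv), EtOH/H2O, rt
Reagents that add atoms: hydroxylamine hydrochloride, Cl.NO
Why: Oxime condensation of an aromatic aldehyde; the free phenol and the benzyl ether are inert.

Step 3
Reactants: 3 (E)-3-(benzyloxy)-4-hydroxy-5-methoxybenzaldehyde oxime; 4 ethylene
Product: 7 2-(benzyloxy)-4-(4,5-dihydroisoxazol-3-yl)-6-methoxyphenol, via hydroximoyl chloride 5 (not isolated), via nitrile oxide 6 (not isolated)
Conditions: NCS (1.05 equiv), DMF, 0 °C→rt; then ethylene (3 bar), KHCO3 (3 equiv), EtOAc, rt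
Reagents that add atoms: none
Why: Oxime chlorination and mild dehydrochlorination give the aryl nitrile oxide, which ethylene traps in a Huisgen 1,3-dipolar cycloaddition to give the 3-aryl-2-isoxazoline, a base- and hydride-stable mask of ArCOCH2CH2OH (no stereocentre).

Step 4
Reactants: 8 ethyl 3-(3,4-dimethoxyphenyl)-3-oxopropanoate
Product: 9 ethyl 2-bromo-3-(3,4-dimethoxyphenyl)-3-oxopropanoate (racemic)
Conditions: NBS (1.05 equiv), Mg(ClO4)2 (10 mol%), EtOAc, 0 °C→rt
Reagents that add atoms: N-bromosuccinimide, O=C1CCC(=O)N1Br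
Why: Lewis-acid-promoted enolisation and electrophilic α-bromination of a β-keto ester; the aroyl-deactivated veratryl ring is not brominated.

Step 5
Reactants: 7 2-(benzyloxy)-4-(4,5-dihydroisoxazol-3-yl)-6-methoxyphenol; 9 ethyl 2-bromo-3-(3,4-dimethoxyphenyl)-3-oxopropanoate
Product: 10 ethyl 2-[2-(benzyloxy)-4-(4,5-dihydroisoxazol-3-yl)-6-methoxyphenoxy]-3-(3,4-dimethoxyphenyl)-3-oxopropanoate (racemic)
Conditions: K2CO3 (1.5 equiv), acetone, rt→40 °C
Reagents that add atoms: none
Why: Williamson-type SN2 O-alkylation of the phenoxide by the doubly activated secondary bromide; both ortho positions and the para position are blocked, so C-alkylation is excluded, and the new centre is deliberately left racemic and labile.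

Step 6
Reactants: 10 ethyl 2-[2-(benzyloxy)-4-(4,5-dihydroisoxazol-3-yl)-6-methoxyphenoxy]-3-(3,4-dimethoxyphenyl)-3-oxopropanoate (racemic)
Product: 11 ethyl (2R,3S)-2-[2-(benzyloxy)-4-(4,5-dihydroisoxazol-3-yl)-6-methoxyphenoxy]-3-(3,4-dimethoxyphenyl)-3-hydroxypropanoate
Conditions: RuCl[(R,R)-TsDPEN](p-cymene) (2 mol%), HCO2H/Et3N 5:2, CH2Cl2, 30 °C
Reagents that add atoms: none
Why: Noyori–Ikariya asymmetric transfer hydrogenation with dynamic kinetic resolution: C8 epimerises rapidly through the enol, the (R,R)-Ru hydride fixes C7 as S by face selection, and only the C8 enantiomer whose Felkin–Anh trajectory (aryloxy anti to hydride) matches that face is reduced, giving the syn (threo) 2R,3S ester, the sense known for α-alkoxy-β-keto esters and assumed here to hold for the α-aryloxy substrate.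

Step 7
Reactants: 11 ethyl (2R,3S)-2-[2-(benzyloxy)-4-(4,5-dihydroisoxazol-3-yl)-6-methoxyphenoxy]-3-(3,4-dimethoxyphenyl)-3-hydroxypropanoate
Product: 12 (1S,2S)-2-[2-(benzyloxy)-4-(4,5-dihydroisoxazol-3-yl)-6-methoxyphenoxy]-1-(3,4-dimethoxyphenyl)propane-1,3-diol
Conditions: LiBH4 (3 equiv), THF, 0 °C→rt; aq NH4Cl
Reagents that add atoms: none
Why: Borohydride reduction of the α-aryloxy-activated ester to the primary alcohol; the cyclic oxime ether is not reduced by LiBH4 and neither stereocentre is touched (the C8 descriptor changes from R to S only through CIP priorities).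

Step 8
Reactants: 12 (1S,2S)-2-[2-(benzyloxy)-4-(4,5-dihydroisoxazol-3-yl)-6-methoxyphenoxy]-1-(3,4-dimethoxyphenyl)propane-1,3-diol
Product: 14 1-[3-(benzyloxy)-4-{[(1S,2S)-1-(3,4-dimethoxyphenyl)-1,3-dihydroxypropan-2-yl]oxy}-5-methoxyphenyl]-3-hydroxypropan-1-one, via β-hydroxy ketimine 13 (not isolated)
Conditions: H2 (1 atm), Raney Ni (W-2), B(OH)3 (3 equiv), MeOH/H2O 5:1, rt
Reagents that add atoms: water, O
Why: Hydrogenolysis of the weak N–O bond followed by boric-acid-buffered hydrolysis of the ketimine (isoxazoline-to-aldol unmasking) releases the β-hydroxy ketone near neutral pH, avoiding dehydration to the enone; any benzyl ether cleaved here is already the target.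

Step 9
Reactants: 14 1-[3-(benzyloxy)-4-{[(1S,2S)-1-(3,4-dimethoxyphenyl)-1,3-dihydroxypropan-2-yl]oxy}-5-methoxyphenyl]-3-hydroxypropan-1-one
Product: 15 1-[4-{[(1S,2S)-1-(3,4-dimethoxyphenyl)-1,3-dihydroxypropan-2-yl]oxy}-3-hydroxy-5-methoxyphenyl]-3-hydroxypropan-1-one (target)
Conditions: H2 (1 atm), 10% Pd/C, EtOAc, rt, stopped at full conversion
Reagents that add atoms: none
Why: Pd-catalysed hydrogenolysis of the aryl benzyl ether in a neutral aprotic solvent is much faster than reduction of the electron-rich aryl ketone or hydrogenolysis of the benzylic alcohol.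

**Compound list**
1 | 5-hydroxyvanillin (3,4-dihydroxy-5-methoxybenzaldehyde) | COc1cc(C=O)cc(O)c1O | starting material
2 | 3-(benzyloxy)-4-hydroxy-5-methoxybenzaldehyde | COc1cc(C=O)cc(OCc2ccccc2)c1O | intermediate
3 | (E)-3-(benzyloxy)-4-hydroxy-5-methoxybenzaldehyde oxime | COc1cc(/C=N/O)cc(OCc2ccccc2)c1O | intermediate
4 | ethylene | C=C | starting material
5 | (Z)-3-(benzyloxy)-N,4-dihydroxy-5-methoxybenzimidoyl chloride (hydroximoyl chloride) | COc1cc(/C(Cl)=N/O)cc(OCc2ccccc2)c1O | intermediate (not isolated)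
6 | 3-(benzyloxy)-4-hydroxy-5-methoxybenzonitrile oxide | COc1cc(C#[N+][O-])cc(OCc2ccccc2)c1O | intermediate (not isolated)
7 | 2-(benzyloxy)-4-(4,5-dihydroisoxazol-3-yl)-6-methoxyphenol | COc1cc(C2=NOCC2)cc(OCc3ccccc3)c1O | intermediate
8 | ethyl 3-(3,4-dimethoxyphenyl)-3-oxopropanoate | CCOC(=O)CC(=O)c1ccc(OC)c(OC)c1 | starting material
9 | ethyl 2-bromo-3-(3,4-dimethoxyphenyl)-3-oxopropanoate (racemic) | CCOC(=O)C(Br)C(=O)c1ccc(OC)c(OC)c1 | intermediate
10 | ethyl 2-[2-(benzyloxy)-4-(4,5-dihydroisoxazol-3-yl)-6-methoxyphenoxy]-3-(3,4-dimethoxyphenyl)-3-oxopropanoate (racemic) | CCOC(=O)C(Oc1c(OCc2ccccc2)cc(C3=NOCC3)cc1OC)C(=O)c4ccc(OC)c(OC)c4 | intermediate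
11 | ethyl (2R,3S)-2-[2-(benzyloxy)-4-(4,5-dihydroisoxazol-3-yl)-6-methoxyphenoxy]-3-(3,4-dimethoxyphenyl)-3-hydroxypropanoate | COc1ccc([C@H](O)[C@H](C(=O)OCC)Oc2c(OCc3ccccc3)cc(C4=NOCC4)cc2OC)cc1OC | intermediate
12 | (1S,2S)-2-[2-(benzyloxy)-4-(4,5-dihydroisoxazol-3-yl)-6-methoxyphenoxy]-1-(3,4-dimethoxyphenyl)propane-1,3-diol | COc1ccc([C@H](O)[C@H](CO)Oc2c(OCc3ccccc3)cc(C4=NOCC4)cc2OC)cc1OC | intermediate
13 | (1S,2S)-2-[2-(benzyloxy)-4-(3-hydroxypropanimidoyl)-6-methoxyphenoxy]-1-(3,4-dimethoxyphenyl)propane-1,3-diol (β-hydroxy ketimine) | COc1ccc([C@H](O)[C@H](CO)Oc2c(OCc3ccccc3)cc(C(=N)CCO)cc2OC)cc1OC | intermediate (not isolated)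
14 | 1-[3-(benzyloxy)-4-{[(1S,2S)-1-(3,4-dimethoxyphenyl)-1,3-dihydroxypropan-2-yl]oxy}-5-methoxyphenyl]-3-hydroxypropan-1-one | COc1ccc([C@H](O)[C@H](CO)Oc2c(OCc3ccccc3)cc(C(=O)CCO)cc2OC)cc1OC | intermediate
15 | 1-[4-{[(1S,2S)-1-(3,4-dimethoxyphenyl)-1,3-dihydroxypropan-2-yl]oxy}-3-hydroxy-5-methoxyphenyl]-3-hydroxypropan-1-one | COc1ccc([C@H](O)[C@H](CO)Oc2c(O)cc(C(=O)CCO)cc2OC)cc1OC | target

**Totals**
Total step count: 9.
Longest linear sequence: 8 steps (1 → 2 → 3 → 7 → 10 → 11 → 12 → 14 → 15, i.e. steps 1, 2, 3, 5, 6, 7, 8, 9).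

**Three steps most likely to fail, with fallbacks**

Step 6 (ATH-DKR). The bulky 2,6-disubstituted aryloxy group may erode the syn:anti ratio or slow the reduction. The fallback sets out from 7 and comes back at 12, using auxiliary-controlled C7–C8 bond formation instead of reduction. Phenol 7 is O-alkylated with purchased (R)-4-benzyl-3-(bromoacetyl)oxazolidin-2-one (K2CO3, acetone, rt) to give (R)-4-benzyl-3-{[2-(benzyloxy)-4-(4,5-dihydroisoxazol-3-yl)-6-methoxyphenoxy]acetyl}oxazolidin-2-one F1. Its Z-boron enolate (Bu2BOTf, iPr2NEt, CH2Cl2, −78 °C) adds to purchased 3,4-dimethoxybenzaldehyde in an Evans syn-aldol reaction to give (R)-4-benzyl-3-[(2R,3S)-2-[2-(benzyloxy)-4-(4,5-dihydroisoxazol-3-yl)-6-methoxyphenoxy]-3-(3,4-dimethoxyphenyl)-3-hydroxypropanoyl]oxazolidin-2-one F2. LiBH4 in wet THF then removes the auxiliary reductively and delivers diol 12 directly.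

Step 3 (nitrile oxide generation beside a free, electron-rich phenol). Ring chlorination by NCS, phenoxide addition to the nitrile oxide, or furoxan formation may dominate. The fallback sets out from 2 and comes back at 7, masking the phenol for the cycloaddition. Aldehyde 2 is converted (MOMCl, iPr2NEt, CH2Cl2) into 3-(benzyloxy)-5-methoxy-4-(methoxymethoxy)benzaldehyde F3, then (NH2OH·HCl, NaOAc) into (E)-3-(benzyloxy)-5-methoxy-4-(methoxymethoxy)benzaldehyde oxime F4. NCS/DMF gives (Z)-3-(benzyloxy)-N-hydroxy-5-methoxy-4-(methoxymethoxy)benzimidoyl chloride F5, which is not isolated. KHCO3 under ethylene converts it through 3-(benzyloxy)-5-methoxy-4-(methoxymethoxy)benzonitrile oxide F6, also not isolated, into 3-[3-(benzyloxy)-5-methoxy-4-(methoxymethoxy)phenyl]-4,5-dihydroisoxazole F7. HCl in MeOH at 40 °C removes the MOM group to give 7; nothing acid-sensitive is present yet.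

Step 5 (SN2 of a doubly ortho-substituted phenoxide on a secondary, enolisable bromide). Enolisation or debromination of 9 may outrun substitution. The fallback sets out from 8 and comes back at 10, replacing SN2 by carbene O–H insertion and bypassing 9. Keto ester 8 undergoes Regitz diazo transfer (p-ABSA, Et3N, MeCN) to give ethyl 2-diazo-3-(3,4-dimethoxyphenyl)-3-oxopropanoate F8. Rh2(OAc)4 (1 mol%) in CH2Cl2 at 40 °C in the presence of phenol 7 then effects rhodium-carbenoid O–H insertion, which is largely insensitive to steric hindrance at the phenol, to give 10.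

**Further compounds**
F1 | step 6 | (R)-4-benzyl-3-{[2-(benzyloxy)-4-(4,5-dihydroisoxazol-3-yl)-6-methoxyphenoxy]acetyl}oxazolidin-2-one | O=C(COc1c(OCc2ccccc2)cc(C3=NOCC3)cc1OC)N4[C@H](Cc5ccccc5)COC4=O
F2 | step 6 | (R)-4-benzyl-3-[(2R,3S)-2-[2-(benzyloxy)-4-(4,5-dihydroisoxazol-3-yl)-6-methoxyphenoxy]-3-(3,4-dimethoxyphenyl)-3-hydroxypropanoyl]oxazolidin-2-one | COc1ccc([C@H](O)[C@H](C(=O)N2[C@H](Cc3ccccc3)COC2=O)Oc4c(OCc5ccccc5)cc(C6=NOCC6)cc4OC)cc1OC
F3 | step 3 | 3-(benzyloxy)-5-methoxy-4-(methoxymethoxy)benzaldehyde | COc1cc(C=O)cc(OCc2ccccc2)c1OCOC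
F4 | step 3 | (E)-3-(benzyloxy)-5-methoxy-4-(methoxymethoxy)benzaldehyde oxime | COc1cc(/C=N/O)cc(OCc2ccccc2)c1OCOC
F5 | step 3 | (Z)-3-(benzyloxy)-N-hydroxy-5-methoxy-4-(methoxymethoxy)benzimidoyl chloride | COc1cc(/C(Cl)=N/O)cc(OCc2ccccc2)c1OCOC
F6 | step 3 | 3-(benzyloxy)-5-methoxy-4-(methoxymethoxy)benzonitrile oxide | COc1cc(C#[N+][O-])cc(OCc2ccccc2)c1OCOC
F7 | step 3 | 3-[3-(benzyloxy)-5-methoxy-4-(methoxymethoxy)phenyl]-4,5-dihydroisoxazole | COc1cc(C2=NOCC2)cc(OCc3ccccc3)c1OCOC
F8 | step 5 | ethyl 2-diazo-3-(3,4-dimethoxyphenyl)-3-oxopropanoate | CCOC(=O)C(=[N+]=[N-])C(=O)c1ccc(OC)c(OC)c1
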